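**Assumption:** the target has no stereocentres (it is achiral), so there is no enantiomer to control. 2,4,5-Trimethylphenol and methyl 2,4-dihydroxy-3,6-dimethylbenzoate (atraric acid) are taken as commercial.

## Retrosynthetic overview

1. Cl goes on last: the des-chloro depside has only one aromatic C–H (ring B, ortho to OH), so chlorination can only go there.
2. Key disconnection is the depside C(aryl)–O bond, not the usual acyl–O bond: ring B carboxylate + ring A aryl(2,4,6-trimethoxyphenyl)iodonium salt. The "phenolic" oxygen comes from the acid.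
3. Ring A iodonium ⇐ aryl iodide ⇐ methyl 2-methoxy-3,5,6-trimethylbenzoate ⇐ 2,4,5-trimethylphenol (Kolbe–Schmitt).
4. Ring B acid ⇐ atraric acid by 4-O-benzylation, 2-O-methylation and saponification.
5. No ring is formed: both benzene rings are bought and re-decorated.

## Route

**Step 1**
Reactants: 1 2,4,5-trimethylphenol
Product: 2 2-hydroxy-3,5,6-trimethylbenzoic acid
Conditions: K2CO3 (3 equiv), CO2 (80 bar), neat, 180 °C, autoclave; then aq. HCl
Reagents that add atoms: carbon dioxide, O=C=O
Why: Kolbe–Schmitt carboxylation (Marasse variant); the phenoxide attacks CO2 at its only free ortho position because the para position is blocked by methyl, as in the thymol to o-thymotic acid case.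

**Step 2**
Reactants: 2 2-hydroxy-3,5,6-trimethylbenzoic acid
Product: 3 methyl 2-methoxy-3,5,6-trimethylbenzoate
Conditions: MeI (3 equiv), K2CO3 (3 equiv), DMF, 50 °C
Reagents that add atoms: iodomethane, CI
Why: SN2 O-alkylation (Williamson type) of both carboxylate and phenoxide; alkylating the carboxylate avoids the steric block that a Fischer esterification of this di-ortho-substituted acid would meet.

**Step 3**
Reactants: 3 methyl 2-methoxy-3,5,6-trimethylbenzoate
Product: 4 methyl 4-iodo-2-methoxy-3,5,6-trimethylbenzoate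
Conditions: NIS (1.2 equiv), TfOH (0.2 equiv), MeCN, 0 °C → rt
Reagents that add atoms: N-iodosuccinimide, O=C1CCC(=O)N1I
Why: Electrophilic aromatic iodination with acid-activated NIS at the only ring C–H left, which is flanked and activated by two methyl groups; the twisted para ester deactivates only weakly.

**Step 4**
Reactants: 4 methyl 4-iodo-2-methoxy-3,5,6-trimethylbenzoate
Product: 6 [3-methoxy-4-(methoxycarbonyl)-2,5,6-trimethylphenyl](2,4,6-trimethoxyphenyl)iodonium tosylate, via aryl hydroxy(tosyloxy)iodane 5 (not isolated)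
Conditions: mCPBA (1.1 equiv), TsOH·H2O (1.1 equiv), MeCN, 77 °C; then 1,3,5-trimethoxybenzene (1.1 equiv), 77 °C → rt; Et2O trituration
Reagents that add atoms: p-toluenesulfonic acid, Cc1ccc(S(=O)(=O)O)cc1; 1,3,5-trimethoxybenzene, COc1cc(OC)cc(OC)c1; mCPBA, OOC(=O)c1cccc(Cl)c1 (its oxygen is in intermediate 5 only)
Why: One-pot diaryliodonium synthesis: oxidation of the aryl iodide to a Koser-type I(III) species, then electrophilic aromatic substitution on the electron-rich trimethoxybenzene; the arene of 4 is fully substituted, so it cannot condense with itself.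

**Step 5**
Reactants: 7 methyl 2,4-dihydroxy-3,6-dimethylbenzoate (atraric acid)
Product: 8 methyl 4-(benzyloxy)-2-hydroxy-3,6-dimethylbenzoate
Conditions: BnBr (1.05 equiv), K2CO3 (1.2 equiv), acetone, reflux
Reagents that add atoms: benzyl bromide, BrCc1ccccc1
Why: Williamson etherification, selective for the 4-OH because the 2-OH is hydrogen-bonded to the ester carbonyl and so less acidic and less nucleophilic.

**Step 6**
Reactants: 8 methyl 4-(benzyloxy)-2-hydroxy-3,6-dimethylbenzoate
Product: 9 methyl 4-(benzyloxy)-2-methoxy-3,6-dimethylbenzoate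
Conditions: MeI (3 equiv), K2CO3 (2 equiv), DMF, 60 °C
Reagents that add atoms: iodomethane, CI
Why: Williamson methylation of the remaining chelated 2-OH, which reacts once a dipolar aprotic solvent and excess MeI are used.

**Step 7**
Reactants: 9 methyl 4-(benzyloxy)-2-methoxy-3,6-dimethylbenzoate
Product: 10 4-(benzyloxy)-2-methoxy-3,6-dimethylbenzoic acid
Conditions: KOH (10 equiv), DMSO/H2O 4:1, 100 °C; then aq. HCl
Reagents that add atoms: potassium hydroxide, [K+].[OH-] (source of the new carboxyl oxygen)
Why: Saponification of a di-ortho-substituted benzoate, which needs poorly solvated hydroxide in DMSO; the benzyl and methyl ethers are inert.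

**Step 8**
Reactants: 10 4-(benzyloxy)-2-methoxy-3,6-dimethylbenzoic acid; 6 [3-methoxy-4-(methoxycarbonyl)-2,5,6-trimethylphenyl](2,4,6-trimethoxyphenyl)iodonium tosylate
Product: 12 methyl 4-{[4-(benzyloxy)-2-methoxy-3,6-dimethylbenzoyl]oxy}-2-methoxy-3,5,6-trimethylbenzoate, via potassium carboxylate 11 (not isolated)
Conditions: t-BuOK (1.0 equiv), toluene, rt, 30 min; then 6 (1.2 equiv), 110 °C
Reagents that add atoms: potassium tert-butoxide, CC(C)(C)[O-].[K+] (its K+ is in intermediate 11 only; all heavy atoms of 12 come from 10 and 6)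
Why: Metal-free O-arylation of a carboxylate with a diaryliodonium salt (ligand exchange at I(III), then ligand coupling); the electron-poorer, di-ortho-methyl ring A aryl is transferred (ortho effect) and the electron-rich trimethoxyphenyl group leaves as its iodide, and neither aryl has an ortho hydrogen, so no aryne pathway exists.

**Step 9**
Reactants: 12 methyl 4-{[4-(benzyloxy)-2-methoxy-3,6-dimethylbenzoyl]oxy}-2-methoxy-3,5,6-trimethylbenzoate
Product: 13 methyl 4-[(4-hydroxy-2-methoxy-3,6-dimethylbenzoyl)oxy]-2-methoxy-3,5,6-trimethylbenzoate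
Conditions: H2 (1 atm), 10% Pd/C, EtOAc, rt
Reagents that add atoms: none
Why: Catalytic hydrogenolysis of the benzyl ether; the hindered aryl ester, the methyl ester and the methyl ethers are not touched.

**Step 10**
Reactants: 13 methyl 4-[(4-hydroxy-2-methoxy-3,6-dimethylbenzoyl)oxy]-2-methoxy-3,5,6-trimethylbenzoate
Product: 14 methyl 4-[(3-chloro-4-hydroxy-6-methoxy-2,5-dimethylbenzoyl)oxy]-2-methoxy-3,5,6-trimethylbenzoate (target)
Conditions: SO2Cl2 (1.05 equiv), CH2Cl2/Et2O, 0 °C
Reagents that add atoms: sulfuryl chloride, O=S(=O)(Cl)Cl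
Why: Electrophilic aromatic chlorination at the only aromatic C–H in the molecule, which is ortho to the free OH and para to OMe; ring A is fully substituted, so regiochemistry is fixed.

## Compound list

1 | 2,4,5-trimethylphenol | Oc1cc(C)c(C)cc1C | starting material
2 | 2-hydroxy-3,5,6-trimethylbenzoic acid | Cc1cc(C)c(O)c(C(=O)O)c1C | intermediate
3 | methyl 2-methoxy-3,5,6-trimethylbenzoate | COC(=O)c1c(C)c(C)cc(C)c1OC | intermediate
4 | methyl 4-iodo-2-methoxy-3,5,6-trimethylbenzoate | COC(=O)c1c(C)c(C)c(I)c(C)c1OC | intermediate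
5 | methyl 4-[hydroxy(tosyloxy)-λ3-iodanyl]-2-methoxy-3,5,6-trimethylbenzoate | COC(=O)c1c(C)c(C)c(I(O)OS(=O)(=O)c2ccc(C)cc2)c(C)c1OC | intermediate (not isolated)
6 | [3-methoxy-4-(methoxycarbonyl)-2,5,6-trimethylphenyl](2,4,6-trimethoxyphenyl)iodonium tosylate | COC(=O)c1c(C)c(C)c([I+]c2c(OC)cc(OC)cc2OC)c(C)c1OC.Cc1ccc(S(=O)(=O)[O-])cc1 | intermediate
7 | methyl 2,4-dihydroxy-3,6-dimethylbenzoate (atraric acid) | COC(=O)c1c(C)cc(O)c(C)c1O | starting material
8 | methyl 4-(benzyloxy)-2-hydroxy-3,6-dimethylbenzoate | COC(=O)c1c(C)cc(OCc2ccccc2)c(C)c1O | intermediate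
9 | methyl 4-(benzyloxy)-2-methoxy-3,6-dimethylbenzoate | COC(=O)c1c(C)cc(OCc2ccccc2)c(C)c1OC | intermediate
10 | 4-(benzyloxy)-2-methoxy-3,6-dimethylbenzoic acid | OC(=O)c1c(C)cc(OCc2ccccc2)c(C)c1OC | intermediate
11 | potassium 4-(benzyloxy)-2-methoxy-3,6-dimethylbenzoate | [K+].[O-]C(=O)c1c(C)cc(OCc2ccccc2)c(C)c1OC | intermediate (not isolated)
12 | methyl 4-{[4-(benzyloxy)-2-methoxy-3,6-dimethylbenzoyl]oxy}-2-methoxy-3,5,6-trimethylbenzoate | COC(=O)c1c(C)c(C)c(OC(=O)c2c(C)cc(OCc3ccccc3)c(C)c2OC)c(C)c1OC | intermediate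
13 | methyl 4-[(4-hydroxy-2-methoxy-3,6-dimethylbenzoyl)oxy]-2-methoxy-3,5,6-trimethylbenzoate | COC(=O)c1c(C)c(C)c(OC(=O)c2c(C)cc(O)c(C)c2OC)c(C)c1OC | intermediate
14 | methyl 4-[(3-chloro-4-hydroxy-6-methoxy-2,5-dimethylbenzoyl)oxy]-2-methoxy-3,5,6-trimethylbenzoate | COC(=O)c1c(C)c(C)c(OC(=O)c2c(C)c(Cl)c(O)c(C)c2OC)c(C)c1OC | target

## Count and risk

Total step count: 10. Longest linear sequence: 7 steps (steps 1, 2, 3, 4, 8, 9, 10); the ring B branch (steps 5–7) joins at step 8.

Three steps most likely to fail:

**Step 8 (carboxylate O-arylation).** Both partners are di-ortho-substituted, and transfer of the wrong aryl or simple decomposition of the salt could dominate. The fallback gives up the C(aryl)–O strategy for acyl–O formation. It sets out from iodide 4: Pd-catalysed hydroxylation with benzaldoxime as hydroxide surrogate (tBuBrettPhos-Pd, Cs2CO3, DMF, 80 °C) gives methyl 4-hydroxy-2-methoxy-3,5,6-trimethylbenzoate F1. This phenol is acylated by acid 10 through its mixed trifluoroacetic anhydride (TFAA, toluene, rt), and the route is rejoined at 12.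

**Step 4 (iodonium salt from the hindered iodide).** Oxidation of the doubly ortho-methylated, ester-bearing iodide to 5 may be slow, or the salt 6 may not crystallise cleanly. The fallback puts the I(III) centre on the other partner. It sets out from 4: I/Mg exchange (i-PrMgCl·LiCl, THF, −30 °C), B(OMe)3 and aqueous acid give [3-methoxy-4-(methoxycarbonyl)-2,5,6-trimethylphenyl]boronic acid F2. Boron-to-iodine(III) exchange with commercial Koser's reagent PhI(OH)OTs (CH2Cl2, rt) gives [3-methoxy-4-(methoxycarbonyl)-2,5,6-trimethylphenyl](phenyl)iodonium tosylate F3. F3 arylates carboxylate 11 under the step 8 conditions, where the ortho effect and the ester favour transfer of the ring A aryl over phenyl, and the route is rejoined at 12.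

**Step 1 (Kolbe–Schmitt carboxylation).** High-pressure carboxylation at a position flanked by OH and methyl may be low-yielding. The fallback replaces electrophilic carboxylation by halogen–metal exchange. It sets out from 1: bromination (Br2, CH2Cl2, 0 °C) at the only free ortho position gives 2-bromo-3,4,6-trimethylphenol F4. Methylation (MeI, K2CO3, DMF) gives 2-bromo-1-methoxy-3,4,6-trimethylbenzene F5. Br/Li exchange (n-BuLi, THF, −78 °C) and inverse quench into methyl chloroformate give the ester directly, so the route is rejoined at 3 and compound 2 is bypassed.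

## Further compounds

F1 | step 8 | methyl 4-hydroxy-2-methoxy-3,5,6-trimethylbenzoate | COC(=O)c1c(C)c(C)c(O)c(C)c1OC
F2 | step 4 | [3-methoxy-4-(methoxycarbonyl)-2,5,6-trimethylphenyl]boronic acid | COC(=O)c1c(C)c(C)c(B(O)O)c(C)c1OC
F3 | step 4 | [3-methoxy-4-(methoxycarbonyl)-2,5,6-trimethylphenyl](phenyl)iodonium tosylate | COC(=O)c1c(C)c(C)c([I+]c2ccccc2)c(C)c1OC.Cc1ccc(S(=O)(=O)[O-])cc1
F4 | step 1 | 2-bromo-3,4,6-trimethylphenol | Oc1c(Br)c(C)c(C)cc1C
F5 | step 1 | 2-bromo-1-methoxy-3,4,6-trimethylbenzene | COc1c(Br)c(C)c(C)cc1C
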